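**Retrosynthetic overview**

- The strategy rests on the benzo ring of the coumarin: C6, C7, C8 and C8a carry four contiguous, mutually different oxygens (OMe, side-chain ether, OMe, lactone O1). These four carbons are taken intact from dimethyl squarate; only C5 and C4a, with C4 as a masked aldehyde, come from an (E)-3,3-diethoxypropenyl group.
- Disconnections, target backwards: diol acetonide; pyranone ring (C3=C4 and O1–C2) by Z-selective olefination and lactonisation of a salicylaldehyde; benzene ring (C4a–C8a) by thermal ring expansion of a 4-alkenyl-4-methoxycyclobutenone; C7–O bond by alkoxide exchange at the β-carbon of that cyclobutenone; alkenyl–squarate bond by vinyllithium addition.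
- Side chain: nerol, Sharpless epoxidation, epoxide hydrolysis with inversion at the tertiary carbon, acetonide.
- Ring order: four-membered ring (purchased), then benzene ring (step 9), then pyranone ring (step 11).

Key step: step 9

Remark: coumarin numbering (O1, C2–C4, C4a, C5–C8, C8a) is used for the target. Compounds 12 and 14 are carried as mixtures of both configurations at ring carbon C4, which becomes planar in step 9.

**Side-chain alcohol**

Step 1
Reactants: 1 nerol
Product: 2 [(2R,3S)-3-methyl-3-(4-methylpent-3-en-1-yl)oxiran-2-yl]methanol ((2R,3S)-2,3-epoxynerol)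
Conditions: Ti(OiPr)4 (cat.), D-(−)-diethyl tartrate (cat.), t-BuOOH, 4 Å MS, CH2Cl2, −20 °C
Reagents that add atoms: tert-butyl hydroperoxide, CC(C)(C)OO
Why: Sharpless asymmetric epoxidation touches only the allylic-alcohol alkene, and the D-(−)-tartrate ligand should deliver oxygen to the face that gives the (2R,3S) epoxide (mirror image of the (2S,3R) product expected with the L-(+)-ligand), which sets C2 and C3.

Step 2
Reactants: 2 (2R,3S)-2,3-epoxynerol
Product: 3 tert-butyl{[(2R,3S)-3-methyl-3-(4-methylpent-3-en-1-yl)oxiran-2-yl]methoxy}diphenylsilane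
Conditions: TBDPSCl, imidazole, DMF, 0 °C → rt
Reagents that add atoms: tert-butyl(chloro)diphenylsilane, CC(C)(C)[Si](Cl)(c1ccccc1)c1ccccc1
Why: Imidazole-promoted silylation of the primary alcohol masks O1, so that the later acetonide can only span O2 and O3, and the epoxide is inert to these conditions.

Step 3
Reactants: 3 silyl ether of the epoxide
Product: 4 (2R,3R)-1-[(tert-butyldiphenylsilyl)oxy]-3,7-dimethyloct-6-ene-2,3-diol
Conditions: HClO4 (cat.), THF/H2O, 0 °C → rt
Reagents that add atoms: water, O
Why: In this acid-catalysed epoxide hydrolysis water should attack the protonated trisubstituted epoxide at the tertiary carbon C3 with inversion while C2 keeps its configuration, so the cis-epoxide gives the (2R,3R)-diol; the silyl ether and the distal alkene tolerate cold dilute acid.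

Step 4
Reactants: 4 (2R,3R)-diol silyl ether
Product: 5 tert-butyl{[(4R,5R)-2,2,5-trimethyl-5-(4-methylpent-3-en-1-yl)-1,3-dioxolan-4-yl]methoxy}diphenylsilane
Conditions: 2,2-dimethoxypropane, PPTS (cat.), CH2Cl2, rt
Reagents that add atoms: 2,2-dimethoxypropane, COC(C)(C)OC
Why: Acid-catalysed transketalisation closes the dioxolane on the only free 1,2-diol without breaking a C–O bond at either stereocentre.

Step 5
Reactants: 5 acetonide silyl ether
Product: 6 [(4R,5R)-2,2,5-trimethyl-5-(4-methylpent-3-en-1-yl)-1,3-dioxolan-4-yl]methanol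
Conditions: Bu4NF, THF, 0 °C → rt
Reagents that add atoms: none
Why: Fluoride-mediated desilylation frees the primary alcohol and leaves the acetonide and the alkene untouched.

**Cyclobutenone precursor**

Step 6
Reactants: 7 3,3-diethoxyprop-1-yne
Product: 8 (E)-tributyl(3,3-diethoxyprop-1-en-1-yl)stannane
Conditions: Bu3SnH, AIBN (cat.), 80 °C, neat
Reagents that add atoms: tributyltin hydride, CCCC[SnH](CCCC)CCCC
Why: Radical hydrostannylation of the terminal alkyne places tin on the terminal carbon, and reversible addition of the stannyl radical should equilibrate the product to the E isomer.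

Step 7
Reactants: 8 (E)-vinylstannane, 9 dimethyl squarate
Product: 12 4-[(E)-3,3-diethoxyprop-1-en-1-yl]-2,3,4-trimethoxycyclobut-2-en-1-one (racemic), via vinyllithium 10 (not isolated), via lithium alkoxide 11 (not isolated)
Conditions: n-BuLi, THF, −78 °C; add to 9, THF, −78 °C; then MeOTf, −78 → 0 °C
Reagents that add atoms: methyl trifluoromethanesulfonate, COS(=O)(=O)C(F)(F)F
Why: Tin–lithium exchange gives the vinyllithium with retention of the E geometry, 1,2-addition to one squarate carbonyl stops at the mono-adduct because the remaining carbonyl is a vinylogous ester, and the tertiary lithium alkoxide is O-methylated in situ by methyl triflate.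

Step 8
Reactants: 12 trimethoxycyclobutenone, 6 side-chain alcohol
Product: 14 4-[(E)-3,3-diethoxyprop-1-en-1-yl]-2,4-dimethoxy-3-{[(4R,5R)-2,2,5-trimethyl-5-(4-methylpent-3-en-1-yl)-1,3-dioxolan-4-yl]methoxy}cyclobut-2-en-1-one (both epimers at C4), via sodium alkoxide 13 (not isolated)
Conditions: 6 (1.2 equiv), NaH (1.1 equiv), THF, 0 °C; then 12, −20 °C → rt
Reagents that add atoms: none
Why: Proposed new method: alkoxide 13 should add to C3, the only electrophilic alkene carbon of 12 (β-carbon of the vinylogous ester; C2 is the α-carbon and C4 is saturated), to give a ketal enolate that expels methoxide, and NaOMe, which is insoluble in THF, should pull this otherwise degenerate transetherification towards 14; the closest known reaction types are the addition–elimination of amines at C3 of squarate-derived 4-substituted 2,3-dimethoxycyclobutenones and the alkoxide transesterification of dialkyl squarates.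

**Benzannulation and completion**

Step 9
Reactants: 14 side-chain-loaded cyclobutenone
Product: 17 6-(diethoxymethyl)-2,4-dimethoxy-3-{[(4R,5R)-2,2,5-trimethyl-5-(4-methylpent-3-en-1-yl)-1,3-dioxolan-4-yl]methoxy}phenol (the diethyl acetal of the salicylaldehyde), via dienylketene 15 (not isolated), via cyclohexadienone 16 (not isolated)
Conditions: degassed PhMe (0.02 M), 110 °C, Ar; crude product taken directly into step 10
Reagents that add atoms: none
Why: Heating should open the C1–C4 bond of the cyclobutenone in a conrotatory 4π process to the (Z)-dienylketene 15, which closes by a thermal disrotatory 6π electrocyclisation between the ketene carbon (future C8a) and the alkene terminus (future C4a) to give cyclohexa-2,4-dienone 16, and enolisation then gives phenol 17. The closest known reaction is the thermal ring expansion of 4-alkenyl-4-alkoxycyclobutenones to hydroquinone monoethers (Moore rearrangement). The one ring formed is the six-membered carbocycle, closed in the 6π electrocyclic mode. No stereocentre is created: the sp3 carbon of 16 is lost on aromatisation and both C4 epimers of 14 converge. The step needs torquoselectivity, secured by the donor methoxy group on C4, which rotates outward and so turns the alkenyl group inward, towards the ketene; the E alkene keeps the acetal out of the closing termini. The oxygen pattern is fixed by ring connectivity: the ketone oxygen becomes the free C8a phenol, C2–OMe becomes C8–OMe, the C3 ether becomes the C7 ether and C4–OMe becomes C6–OMe.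

Step 10
Reactants: 17 phenol acetal
Product: 18 2-hydroxy-3,5-dimethoxy-4-{[(4R,5R)-2,2,5-trimethyl-5-(4-methylpent-3-en-1-yl)-1,3-dioxolan-4-yl]methoxy}benzaldehyde
Conditions: PPTS (cat.), acetone/H2O (10:1), rt
Reagents that add atoms: water, O
Why: In this acetal hydrolysis the acyclic diethyl acetal ionises far more readily than the dioxolane, because its benzylic oxocarbenium ion is stabilised by the para-alkoxy and ortho-hydroxy groups, and acetone as solvent suppresses loss of the acetonide.

Step 11
Reactants: 18 salicylaldehyde, 19 methyl bis(2,2,2-trifluoroethyl)phosphonoacetate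
Product: 21 6,8-dimethoxy-7-{[(4R,5R)-2,2,5-trimethyl-5-(4-methylpent-3-en-1-yl)-1,3-dioxolan-4-yl]methoxy}-2H-chromen-2-one, via Z-cinnamate 20 (not isolated)
Conditions: 19 (1.3 equiv), KN(SiMe3)2 (2.3 equiv), 18-crown-6, THF, −78 °C → rt; aq. NH4Cl
Reagents that add atoms: none
Why: The Still–Gennari variant of the Horner–Wadsworth–Emmons olefination should give the (Z)-cinnamate under kinetic control, and its ortho-phenoxide then closes the pyranone ring by lactonisation with loss of methoxide.

Step 12
Reactants: 21 coumarin acetonide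
Product: 22 7-{[(2R,3R)-2,3-dihydroxy-3,7-dimethyloct-6-en-1-yl]oxy}-6,8-dimethoxy-2H-chromen-2-one
Conditions: AcOH/H2O (4:1), 40 °C
Reagents that add atoms: none
Why: Mild acid-catalysed acetonide hydrolysis cleaves only the ketal C–O bonds, so both stereocentres are untouched, and the lactone, the aryl ether and the trisubstituted alkene tolerate aqueous acetic acid.

**Compound list**

1 | nerol | CC(C)=CCC/C(C)=C\CO | starting material
2 | [(2R,3S)-3-methyl-3-(4-methylpent-3-en-1-yl)oxiran-2-yl]methanol | OC[C@H]1O[C@@]1(C)CCC=C(C)C | intermediate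
3 | tert-butyl{[(2R,3S)-3-methyl-3-(4-methylpent-3-en-1-yl)oxiran-2-yl]methoxy}diphenylsilane | CC(C)(C)[Si](c1ccccc1)(c1ccccc1)OC[C@H]2O[C@@]2(C)CCC=C(C)C | intermediate
4 | (2R,3R)-1-[(tert-butyldiphenylsilyl)oxy]-3,7-dimethyloct-6-ene-2,3-diol | CC(C)(C)[Si](c1ccccc1)(c1ccccc1)OC[C@@H](O)[C@](C)(O)CCC=C(C)C | intermediate
5 | tert-butyl{[(4R,5R)-2,2,5-trimethyl-5-(4-methylpent-3-en-1-yl)-1,3-dioxolan-4-yl]methoxy}diphenylsilane | CC(C)(C)[Si](c1ccccc1)(c1ccccc1)OC[C@H]2OC(C)(C)O[C@]2(C)CCC=C(C)C | intermediate
6 | [(4R,5R)-2,2,5-trimethyl-5-(4-methylpent-3-en-1-yl)-1,3-dioxolan-4-yl]methanol | OC[C@H]1OC(C)(C)O[C@]1(C)CCC=C(C)C | intermediate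
7 | 3,3-diethoxyprop-1-yne | C#CC(OCC)OCC | starting material
8 | (E)-tributyl(3,3-diethoxyprop-1-en-1-yl)stannane | CCCC[Sn](CCCC)(CCCC)/C=C/C(OCC)OCC | intermediate
9 | dimethyl squarate (3,4-dimethoxycyclobut-3-ene-1,2-dione) | COC1=C(OC)C(=O)C1=O | starting material
10 | (E)-(3,3-diethoxyprop-1-en-1-yl)lithium | [Li]/C=C/C(OCC)OCC | intermediate
11 | lithium 1-[(E)-3,3-diethoxyprop-1-en-1-yl]-2,3-dimethoxy-4-oxocyclobut-2-en-1-olate (racemic) | [Li]OC1(/C=C/C(OCC)OCC)C(OC)=C(OC)C1=O | intermediate
12 | 4-[(E)-3,3-diethoxyprop-1-en-1-yl]-2,3,4-trimethoxycyclobut-2-en-1-one (racemic) | O=C1C(OC)=C(OC)C1(OC)/C=C/C(OCC)OCC | intermediate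
13 | sodium [(4R,5R)-2,2,5-trimethyl-5-(4-methylpent-3-en-1-yl)-1,3-dioxolan-4-yl]methanolate | [Na+].[O-]C[C@H]1OC(C)(C)O[C@]1(C)CCC=C(C)C | intermediate
14 | 4-[(E)-3,3-diethoxyprop-1-en-1-yl]-2,4-dimethoxy-3-{[(4R,5R)-2,2,5-trimethyl-5-(4-methylpent-3-en-1-yl)-1,3-dioxolan-4-yl]methoxy}cyclobut-2-en-1-one (both C4 epimers) | O=C1C(OC)=C(OC[C@H]2OC(C)(C)O[C@]2(C)CCC=C(C)C)C1(OC)/C=C/C(OCC)OCC | intermediate
15 | (3Z,5E)-7,7-diethoxy-2,4-dimethoxy-3-(side-chain acetonide oxy)hepta-1,3,5-trien-1-one (dienylketene) | O=C=C(OC)\C(OC[C@H]1OC(C)(C)O[C@]1(C)CCC=C(C)C)=C(OC)/C=C/C(OCC)OCC | intermediate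
16 | 6-(diethoxymethyl)-2,4-dimethoxy-3-(side-chain acetonide oxy)cyclohexa-2,4-dien-1-one | O=C1C(OC)=C(OC[C@H]2OC(C)(C)O[C@]2(C)CCC=C(C)C)C(OC)=CC1C(OCC)OCC | intermediate
17 | 6-(diethoxymethyl)-2,4-dimethoxy-3-{[(4R,5R)-2,2,5-trimethyl-5-(4-methylpent-3-en-1-yl)-1,3-dioxolan-4-yl]methoxy}phenol | CCOC(OCC)c1cc(OC)c(OC[C@H]2OC(C)(C)O[C@]2(C)CCC=C(C)C)c(OC)c1O | intermediate
18 | 2-hydroxy-3,5-dimethoxy-4-{[(4R,5R)-2,2,5-trimethyl-5-(4-methylpent-3-en-1-yl)-1,3-dioxolan-4-yl]methoxy}benzaldehyde | O=Cc1cc(OC)c(OC[C@H]2OC(C)(C)O[C@]2(C)CCC=C(C)C)c(OC)c1O | intermediate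
19 | methyl bis(2,2,2-trifluoroethyl)phosphonoacetate | COC(=O)CP(=O)(OCC(F)(F)F)OCC(F)(F)F | starting material
20 | methyl (Z)-3-[2-hydroxy-3,5-dimethoxy-4-(side-chain acetonide oxy)phenyl]prop-2-enoate (formed as its potassium phenoxide) | COC(=O)/C=C\c1cc(OC)c(OC[C@H]2OC(C)(C)O[C@]2(C)CCC=C(C)C)c(OC)c1O | intermediate
21 | 6,8-dimethoxy-7-{[(4R,5R)-2,2,5-trimethyl-5-(4-methylpent-3-en-1-yl)-1,3-dioxolan-4-yl]methoxy}-2H-chromen-2-one | COc1cc2ccc(=O)oc2c(OC)c1OC[C@H]3OC(C)(C)O[C@]3(C)CCC=C(C)C | intermediate
22 | 7-{[(2R,3R)-2,3-dihydroxy-3,7-dimethyloct-6-en-1-yl]oxy}-6,8-dimethoxy-2H-chromen-2-one | COc1cc2ccc(=O)oc2c(OC)c1OC[C@@H](O)[C@](C)(O)CCC=C(C)C | target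

**Step count**

Total: 12 steps. Longest linear sequence: 10 steps (nerol 1 to 22 through steps 1–5 and 8–12); the squarate branch (steps 6–7) joins at step 8.

**Steps most likely to fail**

1. Step 8. The exchange may stall at an unfavourable equilibrium, or the alkoxide may add to the ring carbonyl and cleave the four-membered ring. The fallback uses known chemistry and attaches the side chain to a phenol after both rings exist; it sets out from 12 and returns at 21. Heating 12 in toluene should give 2-hydroxy-3,4,5-trimethoxybenzaldehyde diethyl acetal F1 by the same ring expansion in its all-methoxy form. PPTS in aqueous acetone then gives 2-hydroxy-3,4,5-trimethoxybenzaldehyde F2. Still–Gennari olefination and lactonisation with 19 gives 6,7,8-trimethoxycoumarin F3. AlCl3 in CH2Cl2 should cleave the C7 methyl ether selectively, since that methoxy group is twisted out of plane between two neighbours and conjugated with the lactone carbonyl, to give 7-hydroxy-6,8-dimethoxycoumarin (isofraxidin) F4. Mitsunobu etherification of F4 with alcohol 6 (PPh3, DIAD, THF) gives 21.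

2. Step 9. The o-hydroxybenzyl acetal may lose ethanol at the reaction temperature to a quinone methide that oligomerises, or the allylic acetal may disturb the 6π closure. The fallback brings in the formyl carbon after the ring expansion; it sets out from 9 and returns at 18. Addition of vinyllithium to 9 and a methyl triflate quench should give 2,3,4-trimethoxy-4-vinylcyclobut-2-en-1-one F5. Exchange with alkoxide 13 as in step 8 gives 2,4-dimethoxy-3-(side-chain acetonide oxy)-4-vinylcyclobut-2-en-1-one F6. Thermolysis in toluene gives 2,4-dimethoxy-3-(side-chain acetonide oxy)phenol F7. Magnesium-mediated ortho-formylation (MgCl2, Et3N, paraformaldehyde, MeCN, reflux) at the only free ortho position gives 18.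

3. Step 11. Attack of the phosphonate anion on the phenoxide-deactivated aldehyde may be slow, and the Z-selectivity may erode, leaving E-cinnamate that cannot lactonise. The fallback enforces the cis geometry with a tether; it sets out from 18 and returns at 21. Acylation of the phenol with diethylphosphonoacetic acid (DCC, DMAP, CH2Cl2) should give 2-formyl-3,5-dimethoxy-... aryl ester, namely 6-formyl-2,4-dimethoxy-3-(side-chain acetonide oxy)phenyl (diethoxyphosphoryl)acetate F8. Intramolecular Horner–Wadsworth–Emmons reaction (LiCl, DBU, MeCN) then closes the pyranone ring directly to 21.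

**Further compounds**

F1 | step 8 | 2-hydroxy-3,4,5-trimethoxybenzaldehyde diethyl acetal | CCOC(OCC)c1cc(OC)c(OC)c(OC)c1O
F2 | step 8 | 2-hydroxy-3,4,5-trimethoxybenzaldehyde | O=Cc1cc(OC)c(OC)c(OC)c1O
F3 | step 8 | 6,7,8-trimethoxycoumarin | COc1cc2ccc(=O)oc2c(OC)c1OC
F4 | step 8 | 7-hydroxy-6,8-dimethoxycoumarin (isofraxidin) | COc1cc2ccc(=O)oc2c(OC)c1O
F5 | step 9 | 2,3,4-trimethoxy-4-vinylcyclobut-2-en-1-one (racemic) | O=C1C(OC)=C(OC)C1(OC)C=C
F6 | step 9 | 2,4-dimethoxy-3-{[(4R,5R)-2,2,5-trimethyl-5-(4-methylpent-3-en-1-yl)-1,3-dioxolan-4-yl]methoxy}-4-vinylcyclobut-2-en-1-one | O=C1C(OC)=C(OC[C@H]2OC(C)(C)O[C@]2(C)CCC=C(C)C)C1(OC)C=C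
F7 | step 9 | 2,4-dimethoxy-3-{[(4R,5R)-2,2,5-trimethyl-5-(4-methylpent-3-en-1-yl)-1,3-dioxolan-4-yl]methoxy}phenol | COc1ccc(O)c(OC)c1OC[C@H]1OC(C)(C)O[C@]1(C)CCC=C(C)C
F8 | step 11 | 6-formyl-2,4-dimethoxy-3-{[(4R,5R)-2,2,5-trimethyl-5-(4-methylpent-3-en-1-yl)-1,3-dioxolan-4-yl]methoxy}phenyl (diethoxyphosphoryl)acetate | CCOP(=O)(OCC)CC(=O)Oc1c(C=O)cc(OC)c(OC[C@H]2OC(C)(C)O[C@]2(C)CCC=C(C)C)c1OC
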